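**Retrosynthetic overview**
1. No ring is built: rings A, B and C and the only stereocentre (C-2, S) are bought together in (2S)-naringenin 1, and C-2 is never touched afterwards.
2. The most acidic phenol of 1 (7-OH) is masked as the MOM ether 2; 2-methylbut-3-en-2-ol 3 is turned, through its lithium alkoxide 4, into the reverse-prenyl donor 5.
3. Key disconnection: the C-3'–CH2 bond of the prenyl group comes from an aromatic Claisen [3,3]-sigmatropic rearrangement of the 4'-O-(1,1-dimethylallyl) ether 6 (from 2 + 5), via dienone 7, to phenol 8.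
4. Endgame: 4'-O-methylation (9), then MOM removal to the target 10.

Assumption: (2S)-naringenin 1 is bought enantiopure (ee checked by chiral HPLC before use), and simple reagents that only deliver a protecting group or a methyl group are listed under "Reagents that add atoms" without a compound number.

**Step 1**
Reactants: 1 (2S)-naringenin
Product: 2 (2S)-5-hydroxy-2-(4-hydroxyphenyl)-7-(methoxymethoxy)chroman-4-one
Conditions: MOMCl (1.05 equiv), i-Pr2NEt (1.2 equiv), DMF, 0 °C
Reagents that add atoms: chloromethyl methyl ether (MOMCl), COCCl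
Why: Williamson-type O-alkylation (MOM acetal formation) in which the amine base ionises only the 7-OH, a vinylogous acid para to the C-4 carbonyl, while the chelated 5-OH and the ordinary 4'-OH stay protonated and C-2 is not involved.

**Step 2**
Reactants: 3 2-methylbut-3-en-2-ol
Product: 5 tert-butyl 2-methylbut-3-en-2-yl carbonate, via lithium 2-methylbut-3-en-2-olate 4 (not isolated)
Conditions: n-BuLi (1.0 equiv), THF, −78 → 0 °C; then Boc2O, 0 °C → rt; H2O quench
Reagents that add atoms: di-tert-butyl dicarbonate (Boc2O), CC(C)(C)OC(=O)OC(=O)OC(C)(C)C; n-butyllithium, [Li]CCCC (supplies only the lithium of 4)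
Why: Alkoxide acylation (carbonate formation) in which the tertiary lithium alkoxide 4 attacks Boc2O and the expelled tert-butyl carbonate collapses to CO2 and tert-butoxide, giving the tertiary allylic carbonate without allylic transposition.

**Step 3**
Reactants: 2 (2S)-5-hydroxy-2-(4-hydroxyphenyl)-7-(methoxymethoxy)chroman-4-one; 5 tert-butyl 2-methylbut-3-en-2-yl carbonate (1.2 equiv)
Product: 6 (2S)-5-hydroxy-7-(methoxymethoxy)-2-[4-(2-methylbut-3-en-2-yloxy)phenyl]chroman-4-one
Conditions: Pd(PPh3)4 (5 mol %), THF, 0 °C → rt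
Reagents that add atoms: none
Why: Decarboxylative Tsuji–Trost O-allylation in which zerovalent palladium ionises 5 to a 1,1-dimethylallyl palladium cation and tert-butoxide, the latter deprotonates the only unchelated phenol (4'-OH), and the phenoxide attacks the more substituted allyl terminus under kinetic control at low temperature to give the tertiary ether, with C-2 untouched under these near-neutral conditions.

**Step 4**
Reactants: 6 (2S)-5-hydroxy-7-(methoxymethoxy)-2-[4-(2-methylbut-3-en-2-yloxy)phenyl]chroman-4-one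
Product: 8 (2S)-5-hydroxy-2-[4-hydroxy-3-(3-methylbut-2-en-1-yl)phenyl]-7-(methoxymethoxy)chroman-4-one, via ring-B prenyl cyclohexadienone 7 (not isolated)
Conditions: PhMe (degassed), 120 °C, sealed tube
Reagents that add atoms: none
Why: Aromatic Claisen rearrangement, a [3,3]-sigmatropic shift that forms the C-3'–CH2 bond with allyl inversion (tertiary ether to linear prenyl group) at either of the two equivalent ortho positions of ring B, after which dienone 7 tautomerises to phenol 8, and the neutral thermal conditions leave C-2 and the MOM ether intact.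

**Step 5**
Reactants: 8 (2S)-5-hydroxy-2-[4-hydroxy-3-(3-methylbut-2-en-1-yl)phenyl]-7-(methoxymethoxy)chroman-4-one
Product: 9 (2S)-5-hydroxy-2-[4-methoxy-3-(3-methylbut-2-en-1-yl)phenyl]-7-(methoxymethoxy)chroman-4-one
Conditions: MeOH (3 equiv), PPh3 (1.5 equiv), DIAD (1.5 equiv, added last), THF, 0 °C → rt
Reagents that add atoms: methanol, CO
Why: Mitsunobu etherification in which the free 4'-phenol (pKa about 10) is the only competent pronucleophile because the 5-OH is locked in a hydrogen bond to the C-4 carbonyl, and the essentially base-free conditions avoid the base-induced ring opening to the chalcone that would racemise C-2.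

**Step 6**
Reactants: 9 (2S)-5-hydroxy-2-[4-methoxy-3-(3-methylbut-2-en-1-yl)phenyl]-7-(methoxymethoxy)chroman-4-one
Product: 10 4'-O-methyllicoflavanone
Conditions: HCl (1.25 M in MeOH), 40 °C
Reagents that add atoms: none
Why: Acid-catalysed acetal cleavage (transacetalisation with methanol) removes the aryl MOM ether under mild conditions in which the prenyl group, having no free ortho-OH, cannot cyclise to a chroman and C-2 is not epimerised, so the (2S) configuration bought in 1 is delivered to the target.

**Compound list**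
1 | (2S)-naringenin, (2S)-5,7-dihydroxy-2-(4-hydroxyphenyl)chroman-4-one | Oc1ccc([C@@H]2CC(=O)c3c(O)cc(O)cc3O2)cc1 | starting material
2 | (2S)-5-hydroxy-2-(4-hydroxyphenyl)-7-(methoxymethoxy)chroman-4-one (7-O-MOM-naringenin) | Oc1ccc([C@@H]2CC(=O)c3c(O)cc(OCOC)cc3O2)cc1 | intermediate
3 | 2-methylbut-3-en-2-ol | CC(C)(O)C=C | starting material
4 | lithium 2-methylbut-3-en-2-olate (formed in the flask, not isolated) | [Li+].[O-]C(C)(C)C=C | intermediate
5 | tert-butyl 2-methylbut-3-en-2-yl carbonate | CC(C)(C)OC(=O)OC(C)(C)C=C | intermediate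
6 | (2S)-5-hydroxy-7-(methoxymethoxy)-2-[4-(2-methylbut-3-en-2-yloxy)phenyl]chroman-4-one | C=CC(C)(C)Oc1ccc([C@@H]2CC(=O)c3c(O)cc(OCOC)cc3O2)cc1 | intermediate
7 | (2S)-5-hydroxy-7-(methoxymethoxy)-2-[3-(3-methylbut-2-en-1-yl)-4-oxocyclohexa-1,5-dien-1-yl]chroman-4-one (ring-B dienone, both epimers at the new sp3 carbon, not isolated) | O=C1C=CC([C@@H]2CC(=O)c3c(O)cc(OCOC)cc3O2)=CC1CC=C(C)C | intermediate
8 | (2S)-5-hydroxy-2-[4-hydroxy-3-(3-methylbut-2-en-1-yl)phenyl]-7-(methoxymethoxy)chroman-4-one | Oc1ccc([C@@H]2CC(=O)c3c(O)cc(OCOC)cc3O2)cc1CC=C(C)C | intermediate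
9 | (2S)-5-hydroxy-2-[4-methoxy-3-(3-methylbut-2-en-1-yl)phenyl]-7-(methoxymethoxy)chroman-4-one | COc1ccc([C@@H]2CC(=O)c3c(O)cc(OCOC)cc3O2)cc1CC=C(C)C | intermediate
10 | 4'-O-methyllicoflavanone, (2S)-5,7-dihydroxy-2-[4-methoxy-3-(3-methylbut-2-en-1-yl)phenyl]chroman-4-one | COc1ccc([C@@H]2CC(=O)c3c(O)cc(O)cc3O2)cc1CC=C(C)C | target

**Totals**
Total step count: 6. Longest linear sequence: 5 steps (1 → 2 → 6 → 8 → 9 → 10); step 2 is a one-step side branch.

**Steps most likely to fail**

The selective mono-protection in step 1 may give mixtures of 7-O-, 4'-O- and bis-MOM ethers. The fallback sets out from 1 and comes back at 2. Compound 1 is peracetylated (Ac2O, pyridine, rt) to (2S)-naringenin triacetate F1. The 7-acetate, the most activated aryl ester, is removed selectively by thiolysis (PhSH, imidazole, NMP, 0 °C) to give (2S)-4',5-di-O-acetylnaringenin F2. Its single free phenol is protected (MOMCl, i-Pr2NEt, CH2Cl2) to give (2S)-4',5-di-O-acetyl-7-O-(methoxymethyl)naringenin F3. Mild methanolysis (NH4OAc, MeOH, rt) then removes both acetates and gives 2.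

The palladium-catalysed reverse O-prenylation in step 3 may give the linear prenyl ether (thermodynamic product), C-allylation, or some reaction at the 5-OH. The fallback sets out from 2 and comes back at 6. Copper-catalysed O-propargylation with 3-chloro-3-methylbut-1-yne (CuCl2 cat., DBU, MeCN, 0 °C, short reaction time) gives (2S)-5-hydroxy-7-(methoxymethoxy)-2-[4-(2-methylbut-3-yn-2-yloxy)phenyl]chroman-4-one F4. Semi-hydrogenation of the alkyne (H2 1 atm, Pd on CaCO3 poisoned with Pb(OAc)2, quinoline, EtOAc) gives 6. The ee is re-checked after the DBU step.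

The thermal Claisen rearrangement in step 4 may lose isoprene from the tertiary ether (returning 2) or be followed by cyclisation of the ortho-prenyl phenol. The fallback sets out from 2 and comes back at 8, building the prenyl group by olefin metathesis instead. O-allylation of 2 with allyl methyl carbonate (Pd(PPh3)4, THF, rt) gives (2S)-2-[4-(allyloxy)phenyl]-5-hydroxy-7-(methoxymethoxy)chroman-4-one F5. Heating (1,2-dichlorobenzene, 190 °C) effects the Claisen rearrangement through the dienone (2S)-5-hydroxy-7-(methoxymethoxy)-2-[4-oxo-3-(prop-2-en-1-yl)cyclohexa-1,5-dien-1-yl]chroman-4-one F6, which is not isolated. This tautomerises to (2S)-2-(3-allyl-4-hydroxyphenyl)-5-hydroxy-7-(methoxymethoxy)chroman-4-one F7. Cross-metathesis of the allyl group with excess 2-methylbut-2-ene (second-generation Grubbs catalyst (H2IMes)(PCy3)Cl2Ru=CHPh, CH2Cl2, 40 °C) gives 8.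

**Further compounds**
F1 | step 1 | (2S)-naringenin triacetate, (2S)-5,7-diacetoxy-2-(4-acetoxyphenyl)chroman-4-one | CC(=O)Oc1ccc([C@@H]2CC(=O)c3c(OC(C)=O)cc(OC(C)=O)cc3O2)cc1
F2 | step 1 | (2S)-4',5-di-O-acetylnaringenin | CC(=O)Oc1ccc([C@@H]2CC(=O)c3c(OC(C)=O)cc(O)cc3O2)cc1
F3 | step 1 | (2S)-4',5-di-O-acetyl-7-O-(methoxymethyl)naringenin | CC(=O)Oc1ccc([C@@H]2CC(=O)c3c(OC(C)=O)cc(OCOC)cc3O2)cc1
F4 | step 3 | (2S)-5-hydroxy-7-(methoxymethoxy)-2-[4-(2-methylbut-3-yn-2-yloxy)phenyl]chroman-4-one | C#CC(C)(C)Oc1ccc([C@@H]2CC(=O)c3c(O)cc(OCOC)cc3O2)cc1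
F5 | step 4 | (2S)-2-[4-(allyloxy)phenyl]-5-hydroxy-7-(methoxymethoxy)chroman-4-one | C=CCOc1ccc([C@@H]2CC(=O)c3c(O)cc(OCOC)cc3O2)cc1
F6 | step 4 | (2S)-5-hydroxy-7-(methoxymethoxy)-2-[4-oxo-3-(prop-2-en-1-yl)cyclohexa-1,5-dien-1-yl]chroman-4-one (not isolated) | O=C1C=CC([C@@H]2CC(=O)c3c(O)cc(OCOC)cc3O2)=CC1CC=C
F7 | step 4 | (2S)-2-(3-allyl-4-hydroxyphenyl)-5-hydroxy-7-(methoxymethoxy)chroman-4-one | Oc1ccc([C@@H]2CC(=O)c3c(O)cc(OCOC)cc3O2)cc1CC=C
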